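Both rings of the drimane are disconnected at once, at C5–C10 (ring A, C1–C5/C10) and C8–C9 (ring B, C5–C10). The key step exploits the placement of the C6 oxygen and the carboxyl carbons C12 (on C8) and C11 (on C9): a C6 carbonyl makes C5 a donor and C8 an acceptor, the C11 carbonyl makes C10 an acceptor and C9 a donor. An acyclic (Z)-silyl dienol ether of a 4-oxo-enoate, tethered through the C4 gem-dimethyl chain to an (E)-β-methyl enoyl oxazolidinone, should therefore close both rings and set C5, C8, C9 and C10 in one copper–bis(oxazoline) double Michael cascade. Reduction, acylation and deprotection complete the target.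

Key step: step 10

Assumption (numbering): drimane numbering is used for all intermediates (ring A = C1–C5 and C10, ring B = C5–C10, C11 on C9, C12 on C8); the target is 5α-H, 6β-acyloxy (axial), 8β-CO2H (axial), 9β-CO2H (equatorial), 10β-CH3, i.e. (1S,2S,4R,4aS,8aS) in decalin numbering.

Assumption (sense of induction): the bis(oxazoline)copper–imide chelate is taken as square planar with an s-cis enoyl group, in which the (S,S)-ligand exposes the Re face at the α-carbon. The (R,R)-ligand, 2,2'-(propane-2,2-diyl)bis[(4R)-4-tert-butyl-4,5-dihydro-1,3-oxazole], is therefore specified; the antipodal ligand would be used if the opposite sense were found.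

Design remarks:
- C12 is carried as a tert-butyl ester, because a small alkyl ester in the axial 8β position would lactonise onto the 6β-hydroxyl after ketone reduction and force a protecting-group detour.
- The (E)-C9=C10 alkene is fixed by a stereoretentive cross-coupling, not by ketone olefination.
- The cascade first delivers the C6 silyl enol ether, which the work-up hydrolyses to the ketone.
- Compounds 1, 4, 9, 12, 24 and 25 are taken as purchased.

Step 1
Reactants: 1 2,2-dimethylpent-4-enal
Product: 2 2,2-dimethylpent-4-en-1-ol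
Conditions: NaBH4, MeOH, 0 °C
Reagents that add atoms: none
Why: Borohydride reduction of a non-enolisable aldehyde, to which the isolated terminal alkene is inert.

Step 2
Reactants: 2 2,2-dimethylpent-4-en-1-ol
Product: 3 5-iodo-4,4-dimethylpent-1-ene
Conditions: I2, PPh3, imidazole, toluene, 90 °C
Reagents that add atoms: iodine, II
Why: Appel-type (Garegg–Samuelsson) iodination, in which the alkoxyphosphonium ion is displaced by iodide in an SN2 step that is slow but clean at the neopentyl carbon on heating and opens no cationic rearrangement path.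

Step 3
Reactants: 4 methyl acetoacetate
Product: 5 methyl (2E)-3-(trifluoromethylsulfonyloxy)but-2-enoate
Conditions: Me4NOH (25% aq), Tf2O, hexanes, 5–10 °C
Reagents that add atoms: trifluoromethanesulfonic anhydride, O=S(=O)(OS(=O)(=O)C(F)(F)F)C(F)(F)F
Why: Stereoselective enol triflation of a β-keto ester, in which the non-chelating tetramethylammonium counter-ion lets the enolate react in its extended form so that the triflate ends up trans to the ester and the methyl group cis to it.

Step 4
Reactants: 3 5-iodo-4,4-dimethylpent-1-ene; 5 methyl (2E)-3-(trifluoromethylsulfonyloxy)but-2-enoate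
Product: 7 methyl (2E)-8-iodo-3,7,7-trimethyloct-2-enoate, via B-alkyl-9-BBN adduct 6 (not isolated)
Conditions: 9-BBN, THF, 0 °C → rt; then 5, PdCl2(dppf) (3 mol %), K3PO4 (3 M aq), THF/DMF, rt
Reagents that add atoms: none
Why: Anti-Markovnikov hydroboration followed by B-alkyl Suzuki–Miyaura coupling, which replaces the triflate with retention and so fixes the (E)-trisubstituted alkene (later C9=C10, methyl cis to the carbonyl), while the neopentyl iodide is inert to 9-BBN and slow in oxidative addition.

Step 5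
Reactants: 7 methyl (2E)-8-iodo-3,7,7-trimethyloct-2-enoate
Product: 8 (2E)-8-iodo-3,7,7-trimethyloct-2-enoic acid
Conditions: LiOH·H2O, THF/MeOH/H2O, 45 °C; then 1 M HCl
Reagents that add atoms: lithium hydroxide, [Li+].[OH-]
Why: Saponification (BAc2), in which hydroxide does not deprotonate the γ-positions, so the alkene geometry is kept, and the neopentyl iodide resists substitution and has no β-hydrogen for elimination.

Step 6
Reactants: 8 (2E)-8-iodo-3,7,7-trimethyloct-2-enoic acid; 9 oxazolidin-2-one
Product: 11 3-[(2E)-8-iodo-3,7,7-trimethyloct-2-enoyl]-1,3-oxazolidin-2-one, via mixed pivalic anhydride 10 (not isolated)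
Conditions: PivCl, Et3N, THF, −20 °C; then LiCl, 9, rt
Reagents that add atoms: none
Why: N-acylation of the oxazolidinone through a mixed anhydride (LiCl/Et3N protocol), in which the hindered pivaloyl carbonyl directs attack to the enoyl carbonyl and no ketene forms that could scramble the alkene geometry.

Step 7
Reactants: 12 mono-tert-butyl fumarate, (2E)-4-tert-butoxy-4-oxobut-2-enoic acid
Product: 13 tert-butyl (2E)-4-chloro-4-oxobut-2-enoate
Conditions: 1-chloro-N,N,2-trimethylprop-1-en-1-amine, CH2Cl2, 0 °C → rt; used crude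
Reagents that add atoms: 1-chloro-N,N,2-trimethylprop-1-en-1-amine, CC(C)=C(Cl)N(C)C
Why: Neutral acid chloride formation with an α-chloroenamine (Ghosez reagent), which releases no HCl and so preserves the tert-butyl ester and the (E)-alkene.

Step 8
Reactants: 11 3-[(2E)-8-iodo-3,7,7-trimethyloct-2-enoyl]-1,3-oxazolidin-2-one; 13 tert-butyl (2E)-4-chloro-4-oxobut-2-enoate
Product: 15 tert-butyl (2E,10E)-6,6,10-trimethyl-4,12-dioxo-12-(2-oxo-1,3-oxazolidin-3-yl)dodeca-2,10-dienoate, via alkylzinc iodide 14 (not isolated)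
Conditions: Zn dust (activated with BrCH2CH2Br and TMSCl), LiCl, THF, 50 °C; decant; then 13, Pd(PPh3)4 (5 mol %), THF, 0 °C → rt
Reagents that add atoms: none
Why: Direct zinc insertion into the primary iodide followed by Negishi acylation under zerovalent palladium catalysis, in which the alkylzinc iodide tolerates imide, ester and enoate groups, has no β-hydrogen and, without copper, does not add in conjugate fashion, so the C5–C6 bond forms with the (E)-oxo-enoate intact.

Step 9
Reactants: 15 tert-butyl (2E,10E)-6,6,10-trimethyl-4,12-dioxo-12-(2-oxo-1,3-oxazolidin-3-yl)dodeca-2,10-dienoate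
Product: 16 tert-butyl (2E,4Z,10E)-4-[tert-butyl(dimethyl)silyloxy]-6,6,10-trimethyl-12-oxo-12-(2-oxo-1,3-oxazolidin-3-yl)dodeca-2,4,10-trienoate
Conditions: TBSOTf, Et3N, CH2Cl2, −78 → 0 °C; chromatography on Et3N-deactivated silica
Reagents that add atoms: tert-butyldimethylsilyl trifluoromethanesulfonate, CC(C)(C)[Si](C)(C)OS(=O)(=O)C(F)(F)F
Why: Soft enolisation and O-silylation of the ketone toward C5, its only enolisable position, gives the 2-silyloxy diene, and the (Z)-enol ether, with the quaternary C4 anti to the alkenyl group and H5 inside the diene, is the expected thermodynamic isomer under amine/silyl triflate conditions.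

Step 10
Reactants: 16 tert-butyl (2E,4Z,10E)-4-[tert-butyl(dimethyl)silyloxy]-6,6,10-trimethyl-12-oxo-12-(2-oxo-1,3-oxazolidin-3-yl)dodeca-2,4,10-trienoate
Product: 19 tert-butyl (1S,2S,4aS,8aS)-5,5,8a-trimethyl-4-oxo-1-(2-oxo-1,3-oxazolidine-3-carbonyl)decahydronaphthalene-2-carboxylate, via ring A ion pair 17 (not isolated), via C6 silyl enol ether 18 (not isolated)
Conditions: [Cu((R,R)-t-Bu-box)](SbF6)2 (10 mol %, from CuCl2, AgSbF6 and the ligand), 4 Å MS, CH2Cl2 (0.01 M), −20 °C → rt; then 1 M HCl, THF, 0 °C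
Reagents that add atoms: none
Why: Proposed new method: the cationic divalent copper complex chelates the two imide carbonyls, C5 of the silyl dienol ether then adds to C10 (Mukaiyama–Michael) and the copper-bound C9 enolate adds to C8 of the silyl-activated enone before bond rotation, so that the cascade is an asynchronous, formally [4+2] process that releases silyl enol ether 18 and the catalyst; the closest known reaction types are bis(oxazoline)copper-catalysed Mukaiyama–Michael additions to N-enoyl oxazolidinones and Lewis-acid-triggered intramolecular double Michael (stepwise Diels–Alder) reactions of silyl dienol ethers with tethered enoates. Ring A closes 6-exo-trig at C10 through a chair-like tether, and ring B closes 6-endo-trig at C8 through the boat-like, imide-endo arrangement of a Diels–Alder transition state. C10 is set by the ligand, whose tert-butyl group is expected to shield the Re face at C9 so that C5 bonds to the Re face of C10. C5 follows from the (Z)-enol ether and the endo geometry (H5 anti to the C10 methyl group, trans fusion), C9 from the (E)-enoyl geometry (C11 cis to the C10 methyl group) and C8 from the (E)-oxo-enoate under suprafacial closure (ester cis to C11 and axial). The step needs chemoselective activation of the imide, which alone can chelate copper, and a boat-like rather than half-chair second closure, since the latter would give the C8 epimer; the pre-stacked ion pair, the Thorpe–Ingold effect of the C4 gem-dimethyl group and the base-free medium (the axial C8 ester is the kinetic product) are relied on for this. C5 is the only nucleophilic carbon, so no regiochemical alternative exists.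

Step 11
Reactants: 19 tert-butyl (1S,2S,4aS,8aS)-5,5,8a-trimethyl-4-oxo-1-(2-oxo-1,3-oxazolidine-3-carbonyl)decahydronaphthalene-2-carboxylate
Product: 21 (1S,2S,4aS,8aS)-2-(tert-butoxycarbonyl)-5,5,8a-trimethyl-4-oxodecahydronaphthalene-1-carboxylic acid, via peroxy acid 20 (not isolated)
Conditions: LiOH, H2O2 (30% aq), THF/H2O (3:1), 0 °C; then Na2SO3 (aq); then 1 M HCl to pH 3
Reagents that add atoms: hydrogen peroxide, OO
Why: Hydroperoxide-mediated imide hydrolysis (LiOOH), in which the small α-effect nucleophile attacks the exocyclic carbonyl even of hindered N-acyl oxazolidinones at 0 °C without touching the tert-butyl ester, the ketone or the C8 and C9 stereocentres, and sulfite reduces the peroxy acid formed.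

Step 12
Reactants: 21 (1S,2S,4aS,8aS)-2-(tert-butoxycarbonyl)-5,5,8a-trimethyl-4-oxodecahydronaphthalene-1-carboxylic acid
Product: 22 di-tert-butyl (1S,2S,4aS,8aS)-5,5,8a-trimethyl-4-oxodecahydronaphthalene-1,2-dicarboxylate
Conditions: tert-butyl 2,2,2-trichloroacetimidate, CH2Cl2/cyclohexane, rt → 40 °C
Reagents that add atoms: tert-butyl 2,2,2-trichloroacetimidate, CC(C)(C)OC(=N)C(Cl)(Cl)Cl
Why: Imidate esterification, in which the carboxylic acid itself protonates the trichloroacetimidate and is O-alkylated by the tert-butyl cation equivalent, a process insensitive to the hindrance at C9 and free of base that could epimerise C8.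

Step 13
Reactants: 22 di-tert-butyl (1S,2S,4aS,8aS)-5,5,8a-trimethyl-4-oxodecahydronaphthalene-1,2-dicarboxylate
Product: 23 di-tert-butyl (1S,2S,4R,4aS,8aS)-4-hydroxy-5,5,8a-trimethyldecahydronaphthalene-1,2-dicarboxylate
Conditions: NaBH4, MeOH/THF, −20 → 0 °C
Reagents that add atoms: none
Why: Substrate-controlled borohydride reduction, in which the β face of C6 is blocked by the axial methyl groups on C4 and C10 and by the axial C8 ester, so hydride enters from the α face and gives the axial 6β-alcohol, while the tert-butyl ester at C8 resists lactonisation onto the 1,3-diaxial alkoxide.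

Step 14
Reactants: 24 (2E,4E)-hexa-2,4-dienal; 25 malonic acid
Product: 27 (2E,4E,6E)-octa-2,4,6-trienoic acid, via hexadienylidenemalonic acid 26 (not isolated)
Conditions: pyridine, piperidine (cat.), 90 °C
Reagents that add atoms: none
Why: Knoevenagel condensation with decarboxylation in the same flask (Doebner modification), which forms the new double bond with (E)-geometry and leaves the dienal geometry unchanged.

Step 15
Reactants: 23 di-tert-butyl (1S,2S,4R,4aS,8aS)-4-hydroxy-5,5,8a-trimethyldecahydronaphthalene-1,2-dicarboxylate; 27 (2E,4E,6E)-octa-2,4,6-trienoic acid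
Product: 29 di-tert-butyl (1S,2S,4R,4aS,8aS)-5,5,8a-trimethyl-4-[(2E,4E,6E)-octa-2,4,6-trienoyloxy]decahydronaphthalene-1,2-dicarboxylate, via Yamaguchi mixed anhydride 28 (not isolated)
Conditions: 27, 2,4,6-trichlorobenzoyl chloride, Et3N, toluene, rt; then 23, DMAP, toluene, 60 °C
Reagents that add atoms: none
Why: Yamaguchi esterification, in which the mixed 2,4,6-trichlorobenzoic anhydride passes the trienoyl group through the acylpyridinium ion to the hindered axial alcohol, with retention at C6 because the C–O bond is not broken.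

Step 16
Reactants: 29 di-tert-butyl (1S,2S,4R,4aS,8aS)-5,5,8a-trimethyl-4-[(2E,4E,6E)-octa-2,4,6-trienoyloxy]decahydronaphthalene-1,2-dicarboxylate
Product: 30 (1S,2S,4R,4aS,8aS)-5,5,8a-trimethyl-4-[(2E,4E,6E)-octa-2,4,6-trienoyloxy]decahydronaphthalene-1,2-dicarboxylic acid (CNP0462207.1)
Conditions: TFA/CH2Cl2 (1:3), 0 °C → rt
Reagents that add atoms: none
Why: Acidolysis of both tert-butyl esters (AAL1, loss of isobutene), which is independent of steric hindrance, leaves the trienoate ester untouched and cannot lead to a C6–C12 lactone because O6 is already acylated.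

Compound list

1 | 2,2-dimethylpent-4-enal | C=CCC(C)(C)C=O | starting material
2 | 2,2-dimethylpent-4-en-1-ol | C=CCC(C)(C)CO | intermediate
3 | 5-iodo-4,4-dimethylpent-1-ene | C=CCC(C)(C)CI | intermediate
4 | methyl acetoacetate | COC(=O)CC(C)=O | starting material
5 | methyl (2E)-3-(trifluoromethylsulfonyloxy)but-2-enoate | COC(=O)/C=C(\C)OS(=O)(=O)C(F)(F)F | intermediate
6 | 9-(5-iodo-4,4-dimethylpentyl)-9-borabicyclo[3.3.1]nonane | ICC(C)(C)CCCB1C2CCCC1CCC2 | intermediate (not isolated)
7 | methyl (2E)-8-iodo-3,7,7-trimethyloct-2-enoate | COC(=O)/C=C(\C)CCCC(C)(C)CI | intermediate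
8 | (2E)-8-iodo-3,7,7-trimethyloct-2-enoic acid | OC(=O)/C=C(\C)CCCC(C)(C)CI | intermediate
9 | oxazolidin-2-one | O=C1NCCO1 | starting material
10 | (2E)-8-iodo-3,7,7-trimethyloct-2-enoic pivalic anhydride | CC(C)(C)C(=O)OC(=O)/C=C(\C)CCCC(C)(C)CI | intermediate (not isolated)
11 | 3-[(2E)-8-iodo-3,7,7-trimethyloct-2-enoyl]-1,3-oxazolidin-2-one | O=C(/C=C(\C)CCCC(C)(C)CI)N1CCOC1=O | intermediate
12 | mono-tert-butyl fumarate, (2E)-4-tert-butoxy-4-oxobut-2-enoic acid | CC(C)(C)OC(=O)/C=C/C(=O)O | starting material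
13 | tert-butyl (2E)-4-chloro-4-oxobut-2-enoate | CC(C)(C)OC(=O)/C=C/C(=O)Cl | intermediate
14 | [(6E)-2,2,6-trimethyl-8-oxo-8-(2-oxo-1,3-oxazolidin-3-yl)oct-6-en-1-yl]zinc iodide | O=C(/C=C(\C)CCCC(C)(C)C[Zn]I)N1CCOC1=O | intermediate (not isolated)
15 | tert-butyl (2E,10E)-6,6,10-trimethyl-4,12-dioxo-12-(2-oxo-1,3-oxazolidin-3-yl)dodeca-2,10-dienoate | CC(C)(C)OC(=O)/C=C/C(=O)CC(C)(C)CCC/C(C)=C/C(=O)N1CCOC1=O | intermediate
16 | tert-butyl (2E,4Z,10E)-4-[tert-butyl(dimethyl)silyloxy]-6,6,10-trimethyl-12-oxo-12-(2-oxo-1,3-oxazolidin-3-yl)dodeca-2,4,10-trienoate (key-step precursor) | CC(C)(C)OC(=O)/C=C/C(O[Si](C)(C)C(C)(C)C)=C/C(C)(C)CCC/C(C)=C/C(=O)N1CCOC1=O | intermediate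
17 | ring A-closed ion pair: copper-bound C9 imide enolate and C6 silyloxocarbenium ion, C5–C10 bond formed, H5 and the C10 methyl group trans (drawn without copper) | CC(C)(C)OC(=O)/C=C/C(=[O+][Si](C)(C)C(C)(C)C)[C@H]1C(C)(C)CCC[C@]1(C)/C=C(\[O-])N2CCOC2=O | intermediate (not isolated)
18 | C6 tert-butyldimethylsilyl enol ether (C6=C7) of 19, both rings closed, 5α-H, 8β-CO2tBu, 9β-imide, 10β-CH3 | CC(C)(C)[Si](C)(C)OC1=C[C@H](C(=O)OC(C)(C)C)[C@H](C(=O)N3CCOC3=O)[C@@]2(C)CCCC(C)(C)[C@H]12 | intermediate (not isolated)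
19 | tert-butyl (1S,2S,4aS,8aS)-5,5,8a-trimethyl-4-oxo-1-(2-oxo-1,3-oxazolidine-3-carbonyl)decahydronaphthalene-2-carboxylate (6-oxodrimane, 5α-H, 8β-CO2tBu axial, 9β-imide equatorial, 10β-CH3) | O=C1C[C@H](C(=O)OC(C)(C)C)[C@H](C(=O)N3CCOC3=O)[C@@]2(C)CCCC(C)(C)[C@H]12 | intermediate
20 | (1S,2S,4aS,8aS)-2-(tert-butoxycarbonyl)-5,5,8a-trimethyl-4-oxodecahydronaphthalene-1-carboperoxoic acid | O=C1C[C@H](C(=O)OC(C)(C)C)[C@H](C(=O)OO)[C@@]2(C)CCCC(C)(C)[C@H]12 | intermediate (not isolated)
21 | (1S,2S,4aS,8aS)-2-(tert-butoxycarbonyl)-5,5,8a-trimethyl-4-oxodecahydronaphthalene-1-carboxylic acid | O=C1C[C@H](C(=O)OC(C)(C)C)[C@H](C(=O)O)[C@@]2(C)CCCC(C)(C)[C@H]12 | intermediate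
22 | di-tert-butyl (1S,2S,4aS,8aS)-5,5,8a-trimethyl-4-oxodecahydronaphthalene-1,2-dicarboxylate | O=C1C[C@H](C(=O)OC(C)(C)C)[C@H](C(=O)OC(C)(C)C)[C@@]2(C)CCCC(C)(C)[C@H]12 | intermediate
23 | di-tert-butyl (1S,2S,4R,4aS,8aS)-4-hydroxy-5,5,8a-trimethyldecahydronaphthalene-1,2-dicarboxylate (6β-OH, axial) | O[C@@H]1C[C@H](C(=O)OC(C)(C)C)[C@H](C(=O)OC(C)(C)C)[C@@]2(C)CCCC(C)(C)[C@H]12 | intermediate
24 | (2E,4E)-hexa-2,4-dienal | C/C=C/C=C/C=O | starting material
25 | malonic acid | OC(=O)CC(=O)O | starting material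
26 | 2-[(2E,4E)-hexa-2,4-dien-1-ylidene]propanedioic acid | C/C=C/C=C/C=C(C(=O)O)C(=O)O | intermediate (not isolated)
27 | (2E,4E,6E)-octa-2,4,6-trienoic acid | C/C=C/C=C/C=C/C(=O)O | intermediate
28 | (2E,4E,6E)-octa-2,4,6-trienoic 2,4,6-trichlorobenzoic anhydride | C/C=C/C=C/C=C/C(=O)OC(=O)c1c(Cl)cc(Cl)cc1Cl | intermediate (not isolated)
29 | di-tert-butyl (1S,2S,4R,4aS,8aS)-5,5,8a-trimethyl-4-[(2E,4E,6E)-octa-2,4,6-trienoyloxy]decahydronaphthalene-1,2-dicarboxylate | C/C=C/C=C/C=C/C(=O)O[C@@H]1C[C@H](C(=O)OC(C)(C)C)[C@H](C(=O)OC(C)(C)C)[C@@]2(C)CCCC(C)(C)[C@H]12 | intermediate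
30 | (1S,2S,4R,4aS,8aS)-5,5,8a-trimethyl-4-[(2E,4E,6E)-octa-2,4,6-trienoyloxy]decahydronaphthalene-1,2-dicarboxylic acid | C/C=C/C=C/C=C/C(=O)O[C@@H]1C[C@H](C(=O)O)[C@H](C(=O)O)[C@@]2(C)CCCC(C)(C)[C@H]12 | target

Total step count: 16.
Longest linear sequence: 13 steps (1, 2, 4, 5, 6, 8, 9, 10, 11, 12, 13, 15, 16).

Steps most likely to fail

Step 10 (proposed new method). Three processes may go wrong:
- The β,β-disubstituted enoyl imide may be too unreactive under catalytic activation, so that protodesilylation of the dienol ether outruns cyclisation.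
- The second closure may leak into a fully stepwise half-chair pathway and erode the configuration at C8.
- Facial discrimination at C10 may be insufficient.

The fallback uses known chemistry, an auxiliary-controlled, Lewis-acid-promoted intramolecular Diels–Alder reaction, and sets out from acid 8. Mixed anhydride 10 is formed as in step 6 and acylates lithiated (4S)-4-benzyl-1,3-oxazolidin-2-one to give (4S)-4-benzyl-3-[(2E)-8-iodo-3,7,7-trimethyloct-2-enoyl]-1,3-oxazolidin-2-one F1. Zinc insertion as in step 8 gives [(6E)-8-[(4S)-4-benzyl-2-oxo-1,3-oxazolidin-3-yl]-2,2,6-trimethyl-8-oxooct-6-en-1-yl]zinc iodide F2 (not isolated). Acylation with 13 under Pd(PPh3)4 catalysis gives tert-butyl (2E,10E)-12-[(4S)-4-benzyl-2-oxo-1,3-oxazolidin-3-yl]-6,6,10-trimethyl-4,12-dioxododeca-2,10-dienoate F3, and TBSOTf/Et3N gives tert-butyl (2E,4Z,10E)-12-[(4S)-4-benzyl-2-oxo-1,3-oxazolidin-3-yl]-4-[tert-butyl(dimethyl)silyloxy]-6,6,10-trimethyl-12-oxododeca-2,4,10-trienoate F4. Me2AlCl (1.4 equiv, CH2Cl2, −30 °C) forms the cationic aluminium chelate of the s-cis imide, in which the benzyl group blocks the Re face at C9. The endo cycloaddition should give the C6 silyl enol ether of the auxiliary-bearing bicycle F5, which acidic work-up hydrolyses to tert-butyl (1S,2S,4aS,8aS)-1-[(4S)-4-benzyl-2-oxo-1,3-oxazolidine-3-carbonyl]-5,5,8a-trimethyl-4-oxodecahydronaphthalene-2-carboxylate F6. LiOH/H2O2 (through peroxy acid 20) removes the auxiliary, and the fallback comes back to the route at acid 21.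

Step 15. Acyl transfer to the 6β-hydroxyl, which is shielded by three syn-axial groups (the methyl groups on C4 and C10 and the C8 ester), may be too slow, and the activated trienoyl donor may isomerise on prolonged heating. The fallback sets out from alcohol 23 and builds the trienoate on the ester instead of transferring it intact. The small, ketene-forming donor diethylphosphonoacetic acid (DCC, DMAP cat., CH2Cl2) should give di-tert-butyl (1S,2S,4R,4aS,8aS)-4-{[(diethoxyphosphoryl)acetyl]oxy}-5,5,8a-trimethyldecahydronaphthalene-1,2-dicarboxylate F7. Horner–Wadsworth–Emmons olefination with (2E,4E)-hexa-2,4-dienal 24 (LiCl, DBU, MeCN) then forms the (2E)-alkene, and the fallback comes back to the route at ester 29.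

Step 8. Conjugate addition, reduction or oligomerisation at the fumaroyl unit of the acid chloride or of the product may compete under the zinc/palladium conditions. The fallback sets out from iodide 11 and forms the C7=C8 bond by olefination instead of bringing in the fumarate intact. Alkylzinc iodide 14 is acylated (Pd(PPh3)4) with 2-(diethoxyphosphoryl)acetyl chloride to give diethyl [(8E)-4,4,8-trimethyl-2,10-dioxo-10-(2-oxo-1,3-oxazolidin-3-yl)dec-8-en-1-yl]phosphonate F8. A Masamune–Roush Horner–Wadsworth–Emmons reaction with tert-butyl glyoxylate (LiCl, i-Pr2NEt, MeCN) should then give the (E)-oxo-enoate, and the fallback comes back to the route at 15.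

Further compounds

F1 | step 10 | (4S)-4-benzyl-3-[(2E)-8-iodo-3,7,7-trimethyloct-2-enoyl]-1,3-oxazolidin-2-one | O=C(/C=C(\C)CCCC(C)(C)CI)N1[C@@H](Cc2ccccc2)COC1=O
F2 | step 10 | [(6E)-8-[(4S)-4-benzyl-2-oxo-1,3-oxazolidin-3-yl]-2,2,6-trimethyl-8-oxooct-6-en-1-yl]zinc iodide | O=C(/C=C(\C)CCCC(C)(C)C[Zn]I)N1[C@@H](Cc2ccccc2)COC1=O
F3 | step 10 | tert-butyl (2E,10E)-12-[(4S)-4-benzyl-2-oxo-1,3-oxazolidin-3-yl]-6,6,10-trimethyl-4,12-dioxododeca-2,10-dienoate | CC(C)(C)OC(=O)/C=C/C(=O)CC(C)(C)CCC/C(C)=C/C(=O)N1[C@@H](Cc2ccccc2)COC1=O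
F4 | step 10 | tert-butyl (2E,4Z,10E)-12-[(4S)-4-benzyl-2-oxo-1,3-oxazolidin-3-yl]-4-[tert-butyl(dimethyl)silyloxy]-6,6,10-trimethyl-12-oxododeca-2,4,10-trienoate | CC(C)(C)OC(=O)/C=C/C(O[Si](C)(C)C(C)(C)C)=C/C(C)(C)CCC/C(C)=C/C(=O)N1[C@@H](Cc2ccccc2)COC1=O
F5 | step 10 | C6 tert-butyldimethylsilyl enol ether (C6=C7) of F6 | CC(C)(C)[Si](C)(C)OC1=C[C@H](C(=O)OC(C)(C)C)[C@H](C(=O)N3[C@@H](Cc4ccccc4)COC3=O)[C@@]2(C)CCCC(C)(C)[C@H]12
F6 | step 10 | tert-butyl (1S,2S,4aS,8aS)-1-[(4S)-4-benzyl-2-oxo-1,3-oxazolidine-3-carbonyl]-5,5,8a-trimethyl-4-oxodecahydronaphthalene-2-carboxylate | O=C1C[C@H](C(=O)OC(C)(C)C)[C@H](C(=O)N3[C@@H](Cc4ccccc4)COC3=O)[C@@]2(C)CCCC(C)(C)[C@H]12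
F7 | step 15 | di-tert-butyl (1S,2S,4R,4aS,8aS)-4-{[(diethoxyphosphoryl)acetyl]oxy}-5,5,8a-trimethyldecahydronaphthalene-1,2-dicarboxylate | CCOP(=O)(OCC)CC(=O)O[C@@H]1C[C@H](C(=O)OC(C)(C)C)[C@H](C(=O)OC(C)(C)C)[C@@]2(C)CCCC(C)(C)[C@H]12
F8 | step 8 | diethyl [(8E)-4,4,8-trimethyl-2,10-dioxo-10-(2-oxo-1,3-oxazolidin-3-yl)dec-8-en-1-yl]phosphonate | CCOP(=O)(OCC)CC(=O)CC(C)(C)CCC/C(C)=C/C(=O)N1CCOC1=O
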